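**Retrosynthetic overview**
1. Target 12 ⇐ O-demethylation of 2-methoxy-6-(12-phenyldodecyl)benzoic acid 10.
2. Key step: 10 ⇐ one-pot three-component union of 3-methoxybenzyne (from 3-fluoroanisole), (12-phenyldodecyl)lithium and CO2. This aryne carbolithiation/carboxylation makes both aryl C–C bonds (chain and CO2H) at once, instead of the usual cross-coupling of the chain onto a preformed salicylate triflate.
3. The alkyllithium ⇐ (12-bromododecyl)benzene ⇐ PhMgBr + 1,12-dibromododecane (Cu-catalysed sp2–sp3 coupling).
4. No ring is formed: both benzene rings are bought in (PhMgBr and 3-fluoroanisole).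

Assumption: the target has no stereocentre and no stereogenic double bond, so it is achiral and "single enantiomer" requires no stereocontrol.

**Step 1**
Reactants: 1 phenylmagnesium bromide; 2 1,12-dibromododecane
Product: 3 (12-bromododecyl)benzene
Conditions: 2 (3 equiv), Li2CuCl4 (3 mol %), THF, −10 °C → rt, slow addition of 1 (1 equiv); excess 2 recovered by Kugelrohr distillation
Reagents that add atoms: none
Why: Kochi-type copper-catalysed Grignard/primary alkyl bromide cross-coupling; the threefold excess of the symmetric dibromide holds the reaction at mono-arylation and the remaining C–Br survives at low temperature.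

**Step 2**
Reactants: 3 (12-bromododecyl)benzene
Product: 4 (12-phenyldodecyl)lithium (titrated Et2O solution, used directly)
Conditions: Li (1 % Na, 2.5 equiv), Et2O, −15 → 0 °C, slow addition of 3, Ar; cannula filtration, titration
Reagents that add atoms: lithium metal, [Li]
Why: reductive lithiation of a primary alkyl bromide (two single-electron transfers at the metal surface); slow addition at low temperature suppresses Wurtz coupling, and the remote phenyl ring and its benzylic CH2 are not metalated in ether.

**Step 3**
Reactants: 4 (12-phenyldodecyl)lithium; 5 3-fluoroanisole (1-fluoro-3-methoxybenzene)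
Product: 10 2-methoxy-6-(12-phenyldodecyl)benzoic acid, via (2-fluoro-6-methoxyphenyl)lithium 6 (not isolated), via 3-methoxybenzyne 7 (not isolated), via [2-methoxy-6-(12-phenyldodecyl)phenyl]lithium 8 (not isolated), via lithium 2-methoxy-6-(12-phenyldodecyl)benzoate 9 (not isolated)
Conditions: 5, n-BuLi (1.0 equiv), THF, −78 °C, 1 h; then 4 (1.5 equiv), −78 → −10 °C, 3 h; then CO2 (g, excess), −78 °C → rt; 2 M HCl (the acid formed from surplus 4 is removed by chromatography)
Reagents that add atoms: carbon dioxide, O=C=O
Why: directed ortho-lithiation between F and OMe gives 6, which loses LiF on warming to aryne 7; the alkyllithium adds at the aryne carbon remote from OMe (inductive/aryne-distortion control, carbanion next to OMe) and the resulting aryllithium 8 is trapped by CO2, a tandem aryne carbolithiation/carboxylation with no stereocentre created.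

**Step 4**
Reactants: 10 2-methoxy-6-(12-phenyldodecyl)benzoic acid
Product: 12 2-hydroxy-6-(12-phenyldodecyl)benzoic acid (target), via 2-bromo-5-(12-phenyldodecyl)-4H-1,3,2-benzodioxaborinin-4-one 11 (not isolated)
Conditions: BBr3 (2.5 equiv), CH2Cl2, −78 → 0 °C, 2 h; then ice/H2O
Reagents that add atoms: none
Why: Lewis-acid aryl methyl ether cleavage, assisted by chelation of boron between the carboxyl and the ortho-OMe (SN2 loss of MeBr), then hydrolysis of chelate 11; the cold conditions avoid decarboxylation of the 6-alkylsalicylic acid and the alkylbenzene terminus is inert.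

**Compound list**
1 | phenylmagnesium bromide | Br[Mg]c1ccccc1 | starting material
2 | 1,12-dibromododecane | BrCCCCCCCCCCCCBr | starting material
3 | (12-bromododecyl)benzene | BrCCCCCCCCCCCCc1ccccc1 | intermediate
4 | (12-phenyldodecyl)lithium | [Li]CCCCCCCCCCCCc1ccccc1 | intermediate
5 | 3-fluoroanisole (1-fluoro-3-methoxybenzene) | COc1cccc(F)c1 | starting material
6 | (2-fluoro-6-methoxyphenyl)lithium | COc1cccc(F)c1[Li] | intermediate
7 | 3-methoxybenzyne (3-methoxy-1,2-didehydrobenzene) | COC1=CC=CC#C1 | intermediate
8 | [2-methoxy-6-(12-phenyldodecyl)phenyl]lithium | COc1cccc(CCCCCCCCCCCCc2ccccc2)c1[Li] | intermediate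
9 | lithium 2-methoxy-6-(12-phenyldodecyl)benzoate | COc1cccc(CCCCCCCCCCCCc2ccccc2)c1C(=O)[O-].[Li+] | intermediate
10 | 2-methoxy-6-(12-phenyldodecyl)benzoic acid | COc1cccc(CCCCCCCCCCCCc2ccccc2)c1C(=O)O | intermediate
11 | 2-bromo-5-(12-phenyldodecyl)-4H-1,3,2-benzodioxaborinin-4-one | O=C1OB(Br)Oc2cccc(CCCCCCCCCCCCc3ccccc3)c12 | intermediate
12 | 2-hydroxy-6-(12-phenyldodecyl)benzoic acid | O=C(O)c1c(O)cccc1CCCCCCCCCCCCc1ccccc1 | target

**Totals**
Total step count: 4. Longest linear sequence: 4 steps (1 + 2 → 3 → 4 → 10 → 12).

**Steps most likely to fail, with fallbacks**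

Step 3 (aryne carbolithiation/carboxylation; risks are aryne self-condensation and low capture by 4). The fallback gives up the aryne and attaches the chain by cross-coupling. It sets out from bromide 3 and comes back at target 12. Zinc insertion into 3 (Zn dust, LiCl, THF, 50 °C) gives (12-phenyldodecyl)zinc bromide F1. Negishi coupling of this (Pd(OAc)2/SPhos, THF, rt → 50 °C) with bought-in 2,2-dimethyl-4-oxo-4H-1,3-benzodioxin-5-yl trifluoromethanesulfonate F2 gives 2,2-dimethyl-5-(12-phenyldodecyl)-4H-1,3-benzodioxin-4-one F3. Opening the acetonide with KOH in THF/H2O at 60 °C, then HCl, gives 12.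

Step 2 (reductive lithiation; risks are Wurtz dimer and a poor titre). The fallback replaces the metal-surface reduction by halogen–lithium exchange. It sets out from 3 and comes back at 4. Finkelstein exchange (NaI, acetone, reflux) gives (12-iodododecyl)benzene F4. Treatment with t-BuLi (2.1 equiv) in pentane/Et2O 3:2 at −78 °C then gives 4 cleanly in solution.

Step 1 (statistical mono-arylation; risks are bis-coupling and a tedious separation from 2). The fallback uses a substrate with only one C–Br and installs the bromide afterwards. It sets out from 1 and comes back at 3. Grignard 1 (2.2 equiv, the first equivalent forming the alkoxide) is coupled with bought-in 12-bromododecan-1-ol F5 (Li2CuCl4 cat., THF, −10 °C → rt) to give 12-phenyldodecan-1-ol F6. An Appel reaction (CBr4, PPh3, CH2Cl2, 0 °C) converts this to 3.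

**Further compounds**
F1 | step 3 | (12-phenyldodecyl)zinc bromide | Br[Zn]CCCCCCCCCCCCc1ccccc1
F2 | step 3 | 2,2-dimethyl-4-oxo-4H-1,3-benzodioxin-5-yl trifluoromethanesulfonate (bought in) | CC1(C)OC(=O)c2c(OS(=O)(=O)C(F)(F)F)cccc2O1
F3 | step 3 | 2,2-dimethyl-5-(12-phenyldodecyl)-4H-1,3-benzodioxin-4-one | CC1(C)OC(=O)c2c(CCCCCCCCCCCCc3ccccc3)cccc2O1
F4 | step 2 | (12-iodododecyl)benzene | ICCCCCCCCCCCCc1ccccc1
F5 | step 1 | 12-bromododecan-1-ol (bought in) | OCCCCCCCCCCCCBr
F6 | step 1 | 12-phenyldodecan-1-ol | OCCCCCCCCCCCCc1ccccc1
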